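## Structural features

- The target is a 1,5-dioxaspiro[2.4]heptane. Its tetrahydrofuran ring (O1–C2–C3–C4–C5) shares the quaternary carbon C3 with an oxirane (C3, C6H2, O7).
- C2 carries a 4-hydroxy-3-methoxyphenyl group and is a benzylic ether carbon. C4 carries a 3-hydroxy-4-methoxybenzyl group. C5 is an unsubstituted OCH2.
- C2, C3 and C4 are three contiguous stereocentres, and the middle one bears no hydrogen. Reading the SMILES, the aryl group at C2, the benzyl group at C4 and the oxirane carbon C6 lie on one face of the ring; the oxirane oxygen O7 lies on the other.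
- The 2,4-cis relation is the opposite of what the classical lactone chemistry of tetrahydrofuran lignans gives, where the aryl and benzyl groups end up trans.
- Fragile groups: the tertiary spiro-oxirane (acid, nucleophiles), the p-hydroxybenzylic C2–O1 bond (ionisation through a quinone methide or benzylic cation), and two free phenols (oxidants).
- The real difficulty is the cis relation of C2 and C4 across a carbon that cannot be epimerised, together with face-selective formation of the oxirane at that carbon.
- The key step exploits the allyl unit C6–C3–C4. If the C3=C4 bond is placed inside a flat 2,5-dihydrofuran, C2 is the only stereocentre, and its aryl group can direct a reagent that adds hydrogen to C4 while moving the double bond out to C3=C6.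

## Logic of the disconnections

17 ⇒ 16. The two phenolic O–Si bonds are cut. The phenols must be masked during the oxidation and the palladium step, and silyl ethers can be removed without acid. The forward step must liberate two phenols without opening the oxirane or ionising the C2–O1 bond.

16 ⇒ 15. The two C–O bonds of the oxirane (C3–O7 and C6–O7) are cut, leaving an exocyclic C3=C6 alkene. This removes the quaternary stereocentre. The forward step must deliver oxygen to the ring face opposite the aryl and benzyl groups, which both flank the alkene on the same face.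

15 ⇒ 14. The C4–H bond is cut and the double bond is moved back into the ring (C3=C4), with a formate on C6. This removes the C4 stereocentre and turns the ring into a flat dihydrofuran whose only stereocentre is C2. The forward step must put hydrogen on C4 rather than C6, and on the face anti to the C2 aryl group.

14 ⇒ 13 ⇒ 12. The formyl C–O bond and then one C6–H bond are cut, leading back to an enal. These are adjustments of oxidation level only. The forward steps must reduce the aldehyde 1,2 and acylate without acid.

12 ⇒ 10 + 8. The O1–C2 bond and the C3=C4 bond are cut. The ring falls into an enal (C2, C3, C6 and the C2 aryl group) and an α-hydroxy ketone (O1, C5, C4 and the benzyl group), both achiral. The forward step must form the C–O bond with control of the enantiotopic face of the enal and then close and dehydrate the aldol.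

10 ⇒ 9. One O–Si bond is cut, leading to a commercial phenolic enal.

8 ⇒ 3 + 4, and 3 ⇒ 1. The bond between the ketone carbon and the CH2OH carbon is cut, giving an arylacetic acid and a two-carbon glycolate-enolate equivalent that loses one carbon as CO2. One O–Si bond is then cut, leading to a commercial phenolic acid. The forward step must acylate on carbon without base.

## Other disconnections considered

Alternative 1: the lignan-lactone route, the first to come to mind.
- Cut: O1–C2 and C2–C3.
- Forward: aldol of the enolate of lactone A1 with aldehyde A2, reduction to a triol, and acid-mediated ring closure to the 3-hydroxymethyl tetrahydrofuran A3. Selenoxide elimination would then give a 3-methylene compound, followed by epoxidation.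
- Ground for rejection: a trans-disubstituted lactone fixes the future C6 and the benzyl group cis on the new ring, and the benzylic closure places the aryl group trans to C6. A3 therefore has aryl and benzyl trans, which is the wrong C2/C4 relation. Correcting it would mean an inversion at C2 into the crowded all-cis array. The route also builds a C3 stereocentre only to destroy it.

Alternative 2: reductive cyclisation of a 1,6-enyne.
- Cut: C3–C4.
- Forward: palladium hydride or stannyl-radical cyclisation of the propargyl cinnamyl ether A4, which would give the skeleton of 15 in one step.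
- Ground for rejection: the C4 centre is formed while C2 sits next to the attacking sp2 carbon. The chair-like picture for 2-substituted hexenyl-type closures places the two substituents trans, and metallacycle pathways put the propargylic substituent on the convex face, again trans. The substrate offers no element that favours cis. The cinnamyl ether could also ionise under Pd–H conditions. Step count would be similar to the chosen plan.

Alternative 3: the 3-ketone route.
- Cut: C3–C6 (and C3–O7).
- Forward: a sulfur ylide (Corey–Chaykovsky) on ketone A5, or methylenation of A5 followed by epoxidation.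
- Ground for rejection: in A5 both stereocentres are α to the carbonyl, and C2–H is also benzylic and α-oxy, so racemisation and epimerisation are expected under ylide conditions. A kinetically adding ylide would attack the open face and place C6 trans to the aryl and benzyl groups, the opposite spiro configuration.

Key step: step 7

Assumption (chemistry): the face selectivity of the amine-catalysed step follows the usual steric-shielding model for diarylprolinol silyl ethers. That model calls for the (R)-catalyst to give (S) at C2 of 12.

## Steps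

Step 1
Reactants: 1 (3-hydroxy-4-methoxyphenyl)acetic acid
Product: 3 [4-methoxy-3-(triisopropylsilyloxy)phenyl]acetic acid, via bis-silylated ester 2 (not isolated)
Conditions: TIPSCl (2.3 equiv), imidazole (5 equiv), DMF, 0 °C to rt; then THF/H2O/AcOH, rt
Reagents that add atoms: triisopropylsilyl chloride, CC(C)[Si](Cl)(C(C)C)C(C)C
Why: Silylation of phenol and acid with TIPSCl/imidazole; the silyl ester is far more labile than the aryl silyl ether and should be hydrolysed selectively in aqueous acetic acid.

Step 2
Reactants: 3 [4-methoxy-3-(triisopropylsilyloxy)phenyl]acetic acid; 4 tris(trimethylsilyloxy)ethene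
Product: 8 1-hydroxy-3-[4-methoxy-3-(triisopropylsilyloxy)phenyl]propan-2-one, via acid chloride 5 (not isolated), via silylated acylation adduct 6 (not isolated), via hydroxy keto acid 7 (not isolated)
Conditions: (COCl)2 (1.3 equiv), DMF (cat.), CH2Cl2, 0 °C to rt, concentrate; 4 (2.2 equiv), neat, 90 °C; then THF/1 M aq HCl, 50 °C
Reagents that add atoms: none
Why: Wissner hydroxymethyl ketone synthesis: the acid chloride C-acylates the ketene bis(silyl) acetal 4, and mild aqueous acid removes the trimethylsilyl groups and decarboxylates the α-hydroxy-β-keto acid. No base is present, so ketene formation from the arylacetyl chloride is avoided.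

Step 3
Reactants: 9 (E)-3-(4-hydroxy-3-methoxyphenyl)prop-2-enal (coniferaldehyde)
Product: 10 (E)-3-[3-methoxy-4-(triisopropylsilyloxy)phenyl]prop-2-enal
Conditions: TIPSCl (1.2 equiv), imidazole (2.5 equiv), DMF, rt
Reagents that add atoms: triisopropylsilyl chloride, CC(C)[Si](Cl)(C(C)C)C(C)C
Why: Standard phenol silylation; the silyl ether also lowers the donor strength of the para oxygen, which keeps the enal electrophilic enough for iminium catalysis.

Step 4
Reactants: 10 (E)-3-[3-methoxy-4-(triisopropylsilyloxy)phenyl]prop-2-enal; 8 1-hydroxy-3-[4-methoxy-3-(triisopropylsilyloxy)phenyl]propan-2-one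
Product: 12 (2S)-2-[3-methoxy-4-(triisopropylsilyloxy)phenyl]-4-[4-methoxy-3-(triisopropylsilyloxy)benzyl]-2,5-dihydrofuran-3-carbaldehyde, via aldol adduct 11 (not isolated)
Conditions: (R)-α,α-diphenylprolinol trimethylsilyl ether (20 mol %), 2-nitrobenzoic acid (20 mol %), 4 Å MS, toluene, rt to 40 °C
Reagents that add atoms: none
Why: Iminium/enamine oxa-Michael–aldol condensation domino, of the kind known for 2H-chromene-3-carbaldehydes and for α-hydroxy ketones with enals: the hydroxyl of 8 adds to C-β of the iminium ion of 10, the enamine closes on the ketone (5-exo-trig aldol), and amine-assisted dehydration gives the conjugated enal. The CPh2OTMS group of the (R)-catalyst should block the Si face of C-β in the s-trans E-iminium ion, so oxygen adds to the Re face and C2 is formed (S); C2 is the only stereocentre that survives the dehydration.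

Step 5
Reactants: 12 (2S)-2-[3-methoxy-4-(triisopropylsilyloxy)phenyl]-4-[4-methoxy-3-(triisopropylsilyloxy)benzyl]-2,5-dihydrofuran-3-carbaldehyde
Product: 13 [(2S)-2-[3-methoxy-4-(triisopropylsilyloxy)phenyl]-4-[4-methoxy-3-(triisopropylsilyloxy)benzyl]-2,5-dihydrofuran-3-yl]methanol
Conditions: NaBH4, CeCl3·7H2O, MeOH/THF, −40 to −20 °C
Reagents that add atoms: none
Why: Luche 1,2-reduction of the enal; the cerium-activated aldehyde is reduced without conjugate reduction and C2 is untouched.

Step 6
Reactants: 13 [(2S)-2-[3-methoxy-4-(triisopropylsilyloxy)phenyl]-4-[4-methoxy-3-(triisopropylsilyloxy)benzyl]-2,5-dihydrofuran-3-yl]methanol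
Product: 14 [(2S)-2-[3-methoxy-4-(triisopropylsilyloxy)phenyl]-4-[4-methoxy-3-(triisopropylsilyloxy)benzyl]-2,5-dihydrofuran-3-yl]methyl formate
Conditions: acetic formic anhydride (preformed, 3 equiv), pyridine, CH2Cl2, 0 °C
Reagents that add atoms: acetic formic anhydride, CC(=O)OC=O
Why: O-formylation of a primary allylic alcohol by a mixed anhydride under buffered conditions; the formyl carbonyl is the more electrophilic one and should be transferred selectively.

Step 7
Reactants: 14 [(2S)-2-[3-methoxy-4-(triisopropylsilyloxy)phenyl]-4-[4-methoxy-3-(triisopropylsilyloxy)benzyl]-2,5-dihydrofuran-3-yl]methyl formate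
Product: 15 (2R,4R)-2-[3-methoxy-4-(triisopropylsilyloxy)phenyl]-4-[4-methoxy-3-(triisopropylsilyloxy)benzyl]-3-methylidenetetrahydrofuran (aryl and benzyl cis)
Conditions: Pd2(dba)3·CHCl3 (2.5 mol %), n-Bu3P (5 mol %), degassed 1,4-dioxane, 60 °C
Reagents that add atoms: none
Why: Tsuji–Mandai hydrogenolysis of an allylic formate: Pd(0)–PBu3 ionises the primary allylic C6–O bond of 14 to a π-allyl palladium formate spanning C6–C3–C4, loss of CO2 gives the π-allyl palladium hydride, and C–H reductive elimination returns Pd(0). The closest known reaction type is the Pd/PBu3-catalysed conversion of cycloalkenylmethyl and other γ,γ-disubstituted allylic formates into exo-methylene or terminal alkenes, where the hydride is transferred inside the coordination sphere to the more substituted allyl terminus. No ring is closed; the step forms the C4–H bond, moves the double bond to the exocyclic C3=C6 position and releases only CO2. The new stereocentre C4 is controlled by C2: the dihydrofuran is flat, the aryl group on C2 (next to the central allyl carbon C3) covers one face, and the Pd(PBu3) fragment should therefore sit on the other; the two diastereomeric π-allyl complexes can interconvert by π–σ–π at the unsubstituted C6 terminus, so the preference should be expressed even if ionisation is unselective. The hydride leaves palladium on the face the metal occupies, so hydrogen enters C4 anti to the aryl group and the benzyl group ends on the aryl face, giving the 2,4-cis isomer (2R,4R). The step needs regioselectivity (hydrogen to C4, not C6), which the 1:1 Pd/PBu3 formate protocol is expected to secure, and chemoselectivity over β-hydride loss toward a furan, which the fast intramolecular decarboxylation and hydride transfer at moderate temperature should secure.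

Step 8
Reactants: 15 (2R,4R)-2-[3-methoxy-4-(triisopropylsilyloxy)phenyl]-4-[4-methoxy-3-(triisopropylsilyloxy)benzyl]-3-methylidenetetrahydrofuran
Product: 16 (3S,4S,7S)-4-[3-methoxy-4-(triisopropylsilyloxy)phenyl]-7-[4-methoxy-3-(triisopropylsilyloxy)benzyl]-1,5-dioxaspiro[2.4]heptane
Conditions: dimethyldioxirane (1.2 equiv, acetone solution), CH2Cl2, −20 to 0 °C
Reagents that add atoms: dimethyldioxirane, CC1(C)OO1
Why: Concerted electrophilic epoxidation of a 1,1-disubstituted alkene by a dioxirane under neutral conditions. The aryl group at C2 and the benzyl group at C4 both lie on one face of the ring, so oxygen should be delivered to the opposite face; O7 then ends trans to both and C6 cis, which fixes C3 as in the target. The silylated arenes should be far less reactive toward the dioxirane than the alkene at low temperature.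

Step 9
Reactants: 16 (3S,4S,7S)-4-[3-methoxy-4-(triisopropylsilyloxy)phenyl]-7-[4-methoxy-3-(triisopropylsilyloxy)benzyl]-1,5-dioxaspiro[2.4]heptane
Product: 17 (3S,4S,7S)-4-(4-hydroxy-3-methoxyphenyl)-7-(3-hydroxy-4-methoxybenzyl)-1,5-dioxaspiro[2.4]heptane (target)
Conditions: TBAF (2.2 equiv), AcOH (2.2 equiv), THF, 0 °C
Reagents that add atoms: none
Why: Fluoride-induced cleavage of the aryl Si–O bonds, buffered with acetic acid so that the phenoxides are protonated and neither the oxirane nor the benzylic C2–O1 bond is exposed to strong base; no stereocentre is touched.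

## Compound list

1 | (3-hydroxy-4-methoxyphenyl)acetic acid | COc1ccc(CC(=O)O)cc1O | starting material
2 | triisopropylsilyl [4-methoxy-3-(triisopropylsilyloxy)phenyl]acetate | COc1ccc(CC(=O)O[Si](C(C)C)(C(C)C)C(C)C)cc1O[Si](C(C)C)(C(C)C)C(C)C | intermediate (not isolated)
3 | [4-methoxy-3-(triisopropylsilyloxy)phenyl]acetic acid | COc1ccc(CC(=O)O)cc1O[Si](C(C)C)(C(C)C)C(C)C | intermediate
4 | tris(trimethylsilyloxy)ethene | C[Si](C)(C)OC=C(O[Si](C)(C)C)O[Si](C)(C)C | starting material
5 | [4-methoxy-3-(triisopropylsilyloxy)phenyl]acetyl chloride | COc1ccc(CC(=O)Cl)cc1O[Si](C(C)C)(C(C)C)C(C)C | intermediate (not isolated)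
6 | trimethylsilyl 4-[4-methoxy-3-(triisopropylsilyloxy)phenyl]-3-oxo-2-(trimethylsilyloxy)butanoate (racemic) | COc1ccc(CC(=O)C(O[Si](C)(C)C)C(=O)O[Si](C)(C)C)cc1O[Si](C(C)C)(C(C)C)C(C)C | intermediate (not isolated)
7 | 2-hydroxy-4-[4-methoxy-3-(triisopropylsilyloxy)phenyl]-3-oxobutanoic acid (racemic) | COc1ccc(CC(=O)C(O)C(=O)O)cc1O[Si](C(C)C)(C(C)C)C(C)C | intermediate (not isolated)
8 | 1-hydroxy-3-[4-methoxy-3-(triisopropylsilyloxy)phenyl]propan-2-one | COc1ccc(CC(=O)CO)cc1O[Si](C(C)C)(C(C)C)C(C)C | intermediate
9 | (E)-3-(4-hydroxy-3-methoxyphenyl)prop-2-enal (coniferaldehyde) | COc1cc(/C=C/C=O)ccc1O | starting material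
10 | (E)-3-[3-methoxy-4-(triisopropylsilyloxy)phenyl]prop-2-enal | COc1cc(/C=C/C=O)ccc1O[Si](C(C)C)(C(C)C)C(C)C | intermediate
11 | (2R)-4-hydroxy-2-[3-methoxy-4-(triisopropylsilyloxy)phenyl]-4-[4-methoxy-3-(triisopropylsilyloxy)benzyl]tetrahydrofuran-3-carbaldehyde (C3 and C4 not defined; both are erased on dehydration) | COc1ccc(CC2(O)CO[C@@H](c3ccc(O[Si](C(C)C)(C(C)C)C(C)C)c(OC)c3)C2C=O)cc1O[Si](C(C)C)(C(C)C)C(C)C | intermediate (not isolated)
12 | (2S)-2-[3-methoxy-4-(triisopropylsilyloxy)phenyl]-4-[4-methoxy-3-(triisopropylsilyloxy)benzyl]-2,5-dihydrofuran-3-carbaldehyde | COc1ccc(CC2=C(C=O)[C@H](c3ccc(O[Si](C(C)C)(C(C)C)C(C)C)c(OC)c3)OC2)cc1O[Si](C(C)C)(C(C)C)C(C)C | intermediate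
13 | [(2S)-2-[3-methoxy-4-(triisopropylsilyloxy)phenyl]-4-[4-methoxy-3-(triisopropylsilyloxy)benzyl]-2,5-dihydrofuran-3-yl]methanol | COc1ccc(CC2=C(CO)[C@H](c3ccc(O[Si](C(C)C)(C(C)C)C(C)C)c(OC)c3)OC2)cc1O[Si](C(C)C)(C(C)C)C(C)C | intermediate
14 | [(2S)-2-[3-methoxy-4-(triisopropylsilyloxy)phenyl]-4-[4-methoxy-3-(triisopropylsilyloxy)benzyl]-2,5-dihydrofuran-3-yl]methyl formate | COc1ccc(CC2=C(COC=O)[C@H](c3ccc(O[Si](C(C)C)(C(C)C)C(C)C)c(OC)c3)OC2)cc1O[Si](C(C)C)(C(C)C)C(C)C | intermediate
15 | (2R,4R)-2-[3-methoxy-4-(triisopropylsilyloxy)phenyl]-4-[4-methoxy-3-(triisopropylsilyloxy)benzyl]-3-methylidenetetrahydrofuran | COc1ccc(C[C@H]2CO[C@@H](c3ccc(O[Si](C(C)C)(C(C)C)C(C)C)c(OC)c3)C2=C)cc1O[Si](C(C)C)(C(C)C)C(C)C | intermediate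
16 | (3S,4S,7S)-4-[3-methoxy-4-(triisopropylsilyloxy)phenyl]-7-[4-methoxy-3-(triisopropylsilyloxy)benzyl]-1,5-dioxaspiro[2.4]heptane | COc1ccc(C[C@H]2CO[C@@H](c3ccc(O[Si](C(C)C)(C(C)C)C(C)C)c(OC)c3)[C@@]23CO3)cc1O[Si](C(C)C)(C(C)C)C(C)C | intermediate
17 | (3S,4S,7S)-4-(4-hydroxy-3-methoxyphenyl)-7-(3-hydroxy-4-methoxybenzyl)-1,5-dioxaspiro[2.4]heptane | COc1ccc(C[C@H]2CO[C@@H](c3ccc(O)c(OC)c3)[C@@]23CO3)cc1O | target

## Step count and least certain steps

Total: 9 steps. Longest linear sequence: 8 steps (1, 2, 4, 5, 6, 7, 8, 9); step 3 is a one-step branch.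

**Step 7 (key step).**
- What may go wrong: hydride delivery to the unsubstituted C6 terminus, which would give the ring-conjugated 3-methyl isomer; too little face discrimination by the C2 aryl group; β-hydride elimination followed by aromatisation; slow ionisation of the crowded tetrasubstituted allyl formate; palladium-mediated isomerisation of the product alkene.
- Fallback: a metal-free sigmatropic transposition that sets out from 13 and returns at 15. Mitsunobu reaction of 13 with 2-nitrobenzenesulfonylhydrazide (PPh3, DEAD, THF, −30 °C) should give the allylic sulfonylhydrazine F1. On warming, F1 loses the sulfinic acid to give the monoalkyl diazene F2. F2 transfers its N–H hydrogen to C4 in a retro-ene step with loss of N2 (Myers reductive transposition). The diazene should fold over the ring face away from the C2 aryl group, so the same cis isomer 15 is expected.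

**Step 4.**
- What may go wrong: the oxa-Michael equilibrium may lie on the side of the components; C-alkylation through the enol of the arylacetone unit may compete; dehydration of the aldol may stall; reversible C–O bond formation may erode the enantiomeric purity.
- Fallback: an alkyne carbocyclisation in place of the aldol, setting out from 10 and returning at 12. Commercial 5-bromo-2-methoxyphenol F3 is silylated (TIPSCl, imidazole) to the aryl bromide F4. Sonogashira coupling of F4 with propargyl alcohol (PdCl2(PPh3)2, CuI, Et3N, 60 °C) gives the arylpropargyl alcohol F5. Combined amine and palladium catalysis on 10 and F5 ((R)-diphenylprolinol trimethylsilyl ether, PdCl2 5 mol %, benzoic acid, toluene) should give oxa-Michael addition and then 5-exo-dig attack of the enamine on the palladium-activated alkyne. This forms the exocyclic benzylidene aldehyde F6, which is not isolated; migration of its double bond into conjugation with the aldehyde gives 12.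

**Step 8.**
- What may go wrong: loss of face selectivity if the ring adopts a conformation with both substituents pseudo-equatorial; oxidation of the electron-rich arenes; rearrangement of the tertiary oxirane during isolation.
- Fallback: dihydroxylation and ring closure, setting out from 15 and returning at 16. OsO4 (cat.)/NMO should add from the same open face to give the diol F7. Selective sulfonylation of the primary hydroxyl (TsCl, Et3N, Bu2SnO cat.) gives the monotosylate F8. DBU then closes the oxirane with retention at C3.

**Step 9.**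
- What may go wrong: opening of the oxirane by fluoride or phenoxide; quinone-methide-type cleavage of the benzylic C2–O1 bond under basic conditions.
- Fallback: reverse the order of the last two operations, setting out from 15 and returning at 17. Desilylation of 15 (TBAF, AcOH) gives the bis-phenol alkene F9. F9 is then epoxidised under phenol-tolerant, weakly basic Payne conditions (H2O2, benzonitrile, KHCO3, MeOH), with the same face preference.

## Further compounds

F1 | step 7 | N-{[(2S)-2-[3-methoxy-4-(triisopropylsilyloxy)phenyl]-4-[4-methoxy-3-(triisopropylsilyloxy)benzyl]-2,5-dihydrofuran-3-yl]methyl}-2-nitrobenzenesulfonohydrazide (N-alkylated at the sulfonylated nitrogen) | COc1ccc(CC2=C(CN(N)S(=O)(=O)c4ccccc4[N+](=O)[O-])[C@H](c3ccc(O[Si](C(C)C)(C(C)C)C(C)C)c(OC)c3)OC2)cc1O[Si](C(C)C)(C(C)C)C(C)C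
F2 | step 7 | {[(2S)-2-[3-methoxy-4-(triisopropylsilyloxy)phenyl]-4-[4-methoxy-3-(triisopropylsilyloxy)benzyl]-2,5-dihydrofuran-3-yl]methyl}diazene | COc1ccc(CC2=C(CN=N)[C@H](c3ccc(O[Si](C(C)C)(C(C)C)C(C)C)c(OC)c3)OC2)cc1O[Si](C(C)C)(C(C)C)C(C)C
F3 | step 4 | 5-bromo-2-methoxyphenol (commercial) | COc1ccc(Br)cc1O
F4 | step 4 | (5-bromo-2-methoxyphenoxy)triisopropylsilane | COc1ccc(Br)cc1O[Si](C(C)C)(C(C)C)C(C)C
F5 | step 4 | 3-[4-methoxy-3-(triisopropylsilyloxy)phenyl]prop-2-yn-1-ol | COc1ccc(C#CCO)cc1O[Si](C(C)C)(C(C)C)C(C)C
F6 | step 4 | (2R)-2-[3-methoxy-4-(triisopropylsilyloxy)phenyl]-4-[4-methoxy-3-(triisopropylsilyloxy)benzylidene]tetrahydrofuran-3-carbaldehyde (C3 and alkene geometry not defined; both are erased on isomerisation) | COc1ccc(C=C2CO[C@@H](c3ccc(O[Si](C(C)C)(C(C)C)C(C)C)c(OC)c3)C2C=O)cc1O[Si](C(C)C)(C(C)C)C(C)C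
F7 | step 8 | (2S,3S,4S)-3-(hydroxymethyl)-2-[3-methoxy-4-(triisopropylsilyloxy)phenyl]-4-[4-methoxy-3-(triisopropylsilyloxy)benzyl]tetrahydrofuran-3-ol | COc1ccc(C[C@H]2CO[C@@H](c3ccc(O[Si](C(C)C)(C(C)C)C(C)C)c(OC)c3)[C@@]2(O)CO)cc1O[Si](C(C)C)(C(C)C)C(C)C
F8 | step 8 | [(2S,3S,4S)-3-hydroxy-2-[3-methoxy-4-(triisopropylsilyloxy)phenyl]-4-[4-methoxy-3-(triisopropylsilyloxy)benzyl]tetrahydrofuran-3-yl]methyl 4-methylbenzenesulfonate | COc1ccc(C[C@H]2CO[C@@H](c3ccc(O[Si](C(C)C)(C(C)C)C(C)C)c(OC)c3)[C@@]2(O)COS(=O)(=O)c4ccc(C)cc4)cc1O[Si](C(C)C)(C(C)C)C(C)C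
F9 | step 9 | 4-[(2R,4R)-4-(3-hydroxy-4-methoxybenzyl)-3-methylidenetetrahydrofuran-2-yl]-2-methoxyphenol | COc1ccc(C[C@H]2CO[C@@H](c3ccc(O)c(OC)c3)C2=C)cc1O
A1 | alternative 1 | (4R)-4-[4-methoxy-3-(triisopropylsilyloxy)benzyl]dihydrofuran-2(3H)-one | COc1ccc(C[C@H]2COC(=O)C2)cc1O[Si](C(C)C)(C(C)C)C(C)C
A2 | alternative 1 | 3-methoxy-4-(triisopropylsilyloxy)benzaldehyde | COc1cc(C=O)ccc1O[Si](C(C)C)(C(C)C)C(C)C
A3 | alternative 1 | [(2S,3R,4R)-2-[3-methoxy-4-(triisopropylsilyloxy)phenyl]-4-[4-methoxy-3-(triisopropylsilyloxy)benzyl]tetrahydrofuran-3-yl]methanol (aryl trans to CH2OH, CH2OH cis to benzyl) | COc1ccc(C[C@H]2CO[C@H](c3ccc(O[Si](C(C)C)(C(C)C)C(C)C)c(OC)c3)[C@H]2CO)cc1O[Si](C(C)C)(C(C)C)C(C)C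
A4 | alternative 2 | (R)-1-[3-methoxy-4-(triisopropylsilyloxy)phenyl]prop-2-yn-1-yl (E)-3-[4-methoxy-3-(triisopropylsilyloxy)phenyl]prop-2-en-1-yl ether | C#C[C@@H](OC/C=C/c1ccc(OC)c(O[Si](C(C)C)(C(C)C)C(C)C)c1)c1ccc(O[Si](C(C)C)(C(C)C)C(C)C)c(OC)c1
A5 | alternative 3 | (2S,4S)-2-[3-methoxy-4-(triisopropylsilyloxy)phenyl]-4-[4-methoxy-3-(triisopropylsilyloxy)benzyl]dihydrofuran-3(2H)-one | COc1ccc(C[C@H]2CO[C@@H](c3ccc(O[Si](C(C)C)(C(C)C)C(C)C)c(OC)c3)C2=O)cc1O[Si](C(C)C)(C(C)C)C(C)C
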